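**Retrosynthetic overview**
- The oxirane is the only ring made (the arene is bought). It is closed last by intramolecular O-alkylation of the tertiary hydroxyl onto a primary mesylate, which touches no bond at the stereocentre.
- The quaternary (R) centre and the isovalerate are installed together by lipase desymmetrisation of a prochiral 2-arylpropane-1,2,3-triol with vinyl isovalerate.
- The aryl tiglate is put on at the bis-silyl ether stage (benzyl off, tigloyl on), so a free phenol never sits next to the epoxide.
- The 2-arylglycerol skeleton comes from an aryllithium (ortho-brominated 4-methoxy-3-methylphenol benzyl ether) and 1,3-bis(silyloxy)acetone.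

Target as read: tiglate (E) ester of a 1,2,4,5-tetrasubstituted arene carrying a 2,2-disubstituted oxirane whose single stereocentre is R.

Assumption: the lipase acylates the pro-R hydroxymethyl arm of triol 14; this sense is not known for this substrate and must be confirmed on the first run (the fallback for step 8 covers the opposite sense).

**Route**

Step 1
Reactants: 1 4-methoxy-3-methylphenol; 2 N-bromosuccinimide
Product: 3 2-bromo-4-methoxy-5-methylphenol
Conditions: NBS (1.0 equiv), MeCN, 0 °C, dark
Reagents that add atoms: N-bromosuccinimide, O=C1CCC(=O)N1Br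
Why: Electrophilic aromatic bromination goes to the only unhindered position that is ortho to OH and para to the methyl group, which is where the side chain is needed.

Step 2
Reactants: 3 2-bromo-4-methoxy-5-methylphenol; 4 benzyl bromide
Product: 5 1-(benzyloxy)-2-bromo-4-methoxy-5-methylbenzene
Conditions: BnBr, K2CO3, DMF, rt
Reagents that add atoms: benzyl bromide, BrCc1ccccc1
Why: Williamson ether synthesis masks the acidic phenol for the organolithium step with a group that comes off later by neutral hydrogenolysis.

Step 3
Reactants: 5 1-(benzyloxy)-2-bromo-4-methoxy-5-methylbenzene; 6 n-butyllithium; 7 1,3-bis[(tert-butyldimethylsilyl)oxy]propan-2-one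
Product: 10 2-[2-(benzyloxy)-5-methoxy-4-methylphenyl]-1,3-bis[(tert-butyldimethylsilyl)oxy]propan-2-ol, via aryllithium 8 (not isolated), via lithium alkoxide 9 (not isolated)
Conditions: n-BuLi, THF, −78 °C, 30 min; then 7, −78 → −20 °C; H2O quench
Reagents that add atoms: 1,3-bis[(tert-butyldimethylsilyl)oxy]propan-2-one, CC(C)(C)[Si](C)(C)OCC(=O)CO[Si](C)(C)C(C)(C)C
Why: Bromine–lithium exchange followed by 1,2-addition of the aryllithium to the ketone builds the tertiary carbinol, which is still achiral (prochiral) because its two CH2OTBS arms are identical.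

Step 4
Reactants: 10 2-[2-(benzyloxy)-5-methoxy-4-methylphenyl]-1,3-bis[(tert-butyldimethylsilyl)oxy]propan-2-ol
Product: 11 2-{1,3-bis[(tert-butyldimethylsilyl)oxy]-2-hydroxypropan-2-yl}-4-methoxy-5-methylphenol
Conditions: H2 (1 atm), 10% Pd/C, EtOAc, rt
Reagents that add atoms: none
Why: Catalytic hydrogenolysis of the benzyl ether in neutral EtOAc leaves the silyl ethers and the non-acidified tertiary benzylic alcohol intact.

Step 5
Reactants: 11 2-{1,3-bis[(tert-butyldimethylsilyl)oxy]-2-hydroxypropan-2-yl}-4-methoxy-5-methylphenol; 12 tigloyl chloride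
Product: 13 2-{1,3-bis[(tert-butyldimethylsilyl)oxy]-2-hydroxypropan-2-yl}-4-methoxy-5-methylphenyl (E)-2-methylbut-2-enoate
Conditions: tigloyl chloride, pyridine, DMAP (cat.), CH2Cl2, 0 °C → rt
Reagents that add atoms: tigloyl chloride [(E)-2-methylbut-2-enoyl chloride], C/C=C(\C)C(=O)Cl
Why: DMAP-catalysed O-acylation (nucleophilic acyl substitution) takes place only at the phenol because the tertiary alcohol is too hindered, and pyridine instead of a trialkylamine avoids vinylketene formation so the E olefin stays conjugated.

Step 6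
Reactants: 13 2-{1,3-bis[(tert-butyldimethylsilyl)oxy]-2-hydroxypropan-2-yl}-4-methoxy-5-methylphenyl (E)-2-methylbut-2-enoate
Product: 14 4-methoxy-5-methyl-2-(1,2,3-trihydroxypropan-2-yl)phenyl (E)-2-methylbut-2-enoate
Conditions: HF·pyridine, pyridine, THF, 0 °C → rt
Reagents that add atoms: none
Why: Buffered fluoride-mediated desilylation removes both primary TBS ethers without cleaving or migrating the aryl ester and releases the prochiral 2-arylglycerol.

Step 7
Reactants: 15 3-methylbutanoic acid; 16 vinyl acetate
Product: 17 vinyl 3-methylbutanoate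
Conditions: vinyl acetate (excess, solvent), Pd(OAc)2 (cat.), KOH (cat.), rt; distil
Reagents that add atoms: vinyl acetate, CC(=O)OC=C
Why: Pd(II)-catalysed transvinylation (vinyl interchange), driven by excess vinyl acetate, gives the irreversible acyl donor needed for the enzymatic step.

Step 8
Reactants: 14 4-methoxy-5-methyl-2-(1,2,3-trihydroxypropan-2-yl)phenyl (E)-2-methylbut-2-enoate; 17 vinyl 3-methylbutanoate
Product: 18 2-[(2R)-1,2-dihydroxy-3-(3-methylbutanoyloxy)propan-2-yl]-4-methoxy-5-methylphenyl (E)-2-methylbut-2-enoate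
Conditions: lipase (Burkholderia cepacia lipase, immobilised), 17 (3 equiv), MTBE, 30 °C; filter off enzyme, use promptly
Reagents that add atoms: vinyl 3-methylbutanoate, CC(C)CC(=O)OC=C
Why: Lipase-catalysed irreversible transesterification (enantiotopic-group-selective desymmetrisation of a prochiral 2-substituted glycerol) acylates only the pro-R primary hydroxyl, which creates the quaternary stereocentre as R, and the vinyl alcohol released tautomerises to acetaldehyde so the step cannot reverse.

Step 9
Reactants: 18 2-[(2R)-1,2-dihydroxy-3-(3-methylbutanoyloxy)propan-2-yl]-4-methoxy-5-methylphenyl (E)-2-methylbut-2-enoate; 19 methanesulfonyl chloride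
Product: 20 2-[(2S)-2-hydroxy-1-(methanesulfonyloxy)-3-(3-methylbutanoyloxy)propan-2-yl]-4-methoxy-5-methylphenyl (E)-2-methylbut-2-enoate
Conditions: MsCl, Et3N, CH2Cl2, −30 °C, 30 min
Reagents that add atoms: methanesulfonyl chloride, CS(=O)(=O)Cl
Why: Selective sulfonylation (mesylation) of the remaining primary hydroxyl, short and cold to prevent the 1,3-acyl migration that would erode ee; the descriptor becomes S only because CH2OMs outranks CH2O-acyl, the spatial arrangement is unchanged.

Step 10
Reactants: 20 2-[(2S)-2-hydroxy-1-(methanesulfonyloxy)-3-(3-methylbutanoyloxy)propan-2-yl]-4-methoxy-5-methylphenyl (E)-2-methylbut-2-enoate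
Product: 21 4-methoxy-5-methyl-2-[(2R)-2-[(3-methylbutanoyloxy)methyl]oxiran-2-yl]phenyl (E)-2-methylbut-2-enoate
Conditions: DBU, CH2Cl2, 0 °C → rt
Reagents that add atoms: none
Why: Intramolecular Williamson etherification (3-exo-tet SN2) of the tertiary hydroxyl onto the primary mesylate with a non-nucleophilic amidine base closes the oxirane without breaking any bond at the stereocentre, so the configuration is retained and reads R in the epoxide.

**Compound list**
1 | 4-methoxy-3-methylphenol | COc1ccc(O)cc1C | starting material
2 | N-bromosuccinimide | O=C1CCC(=O)N1Br | starting material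
3 | 2-bromo-4-methoxy-5-methylphenol | COc1cc(Br)c(O)cc1C | intermediate
4 | benzyl bromide | BrCc1ccccc1 | starting material
5 | 1-(benzyloxy)-2-bromo-4-methoxy-5-methylbenzene | COc1cc(Br)c(OCc2ccccc2)cc1C | intermediate
6 | n-butyllithium | [Li]CCCC | starting material
7 | 1,3-bis[(tert-butyldimethylsilyl)oxy]propan-2-one | CC(C)(C)[Si](C)(C)OCC(=O)CO[Si](C)(C)C(C)(C)C | starting material
8 | [2-(benzyloxy)-5-methoxy-4-methylphenyl]lithium (not isolated) | COc1cc([Li])c(OCc2ccccc2)cc1C | intermediate
9 | lithium 2-[2-(benzyloxy)-5-methoxy-4-methylphenyl]-1,3-bis[(tert-butyldimethylsilyl)oxy]propan-2-olate (not isolated) | COc1cc(C(O[Li])(CO[Si](C)(C)C(C)(C)C)CO[Si](C)(C)C(C)(C)C)c(OCc2ccccc2)cc1C | intermediate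
10 | 2-[2-(benzyloxy)-5-methoxy-4-methylphenyl]-1,3-bis[(tert-butyldimethylsilyl)oxy]propan-2-ol | COc1cc(C(O)(CO[Si](C)(C)C(C)(C)C)CO[Si](C)(C)C(C)(C)C)c(OCc2ccccc2)cc1C | intermediate
11 | 2-{1,3-bis[(tert-butyldimethylsilyl)oxy]-2-hydroxypropan-2-yl}-4-methoxy-5-methylphenol | COc1cc(C(O)(CO[Si](C)(C)C(C)(C)C)CO[Si](C)(C)C(C)(C)C)c(O)cc1C | intermediate
12 | tigloyl chloride [(E)-2-methylbut-2-enoyl chloride] | C/C=C(\C)C(=O)Cl | starting material
13 | 2-{1,3-bis[(tert-butyldimethylsilyl)oxy]-2-hydroxypropan-2-yl}-4-methoxy-5-methylphenyl (E)-2-methylbut-2-enoate | C/C=C(\C)C(=O)Oc1cc(C)c(OC)cc1C(O)(CO[Si](C)(C)C(C)(C)C)CO[Si](C)(C)C(C)(C)C | intermediate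
14 | 4-methoxy-5-methyl-2-(1,2,3-trihydroxypropan-2-yl)phenyl (E)-2-methylbut-2-enoate (achiral, prochiral) | C/C=C(\C)C(=O)Oc1cc(C)c(OC)cc1C(O)(CO)CO | intermediate
15 | 3-methylbutanoic acid (isovaleric acid) | CC(C)CC(=O)O | starting material
16 | vinyl acetate | CC(=O)OC=C | starting material
17 | vinyl 3-methylbutanoate (vinyl isovalerate) | CC(C)CC(=O)OC=C | intermediate
18 | 2-[(2R)-1,2-dihydroxy-3-(3-methylbutanoyloxy)propan-2-yl]-4-methoxy-5-methylphenyl (E)-2-methylbut-2-enoate | C/C=C(\C)C(=O)Oc1cc(C)c(OC)cc1[C@](O)(COC(=O)CC(C)C)CO | intermediate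
19 | methanesulfonyl chloride | CS(=O)(=O)Cl | starting material
20 | 2-[(2S)-2-hydroxy-1-(methanesulfonyloxy)-3-(3-methylbutanoyloxy)propan-2-yl]-4-methoxy-5-methylphenyl (E)-2-methylbut-2-enoate | C/C=C(\C)C(=O)Oc1cc(C)c(OC)cc1[C@](O)(COC(=O)CC(C)C)COS(C)(=O)=O | intermediate
21 | 4-methoxy-5-methyl-2-[(2R)-2-[(3-methylbutanoyloxy)methyl]oxiran-2-yl]phenyl (E)-2-methylbut-2-enoate (CNP0108422.1) | C/C=C(\C)C(=O)Oc1cc(C)c(OC)cc1[C@]1(COC(=O)CC(C)C)CO1 | target

**Step count**
Total steps: 10. Longest linear sequence: 9 (steps 1–6 and 8–10); step 7 is a one-step side branch that feeds step 8.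

**Steps most likely to fail**

Step 3 (aryllithium addition). Ketone 7 is enolisable and flanked by two bulky silyloxymethyl groups, so proton transfer can return debrominated arene. The fallback changes the C3 electrophile to a non-enolisable one at a higher oxidation level. It sets out from 5: aryllithium 8 is generated as before and added to diethyl oxomalonate, giving after aqueous quench of the lithium alkoxide of the adduct F1 the tartronate diethyl 2-[2-(benzyloxy)-5-methoxy-4-methylphenyl]-2-hydroxypropanedioate F2. Reduction of both esters (LiAlH4, THF, 0 °C) gives 2-[2-(benzyloxy)-5-methoxy-4-methylphenyl]propane-1,2,3-triol F3. Silylation of the two primary hydroxyls (TBSCl, imidazole, DMF, 0 °C) comes back to the route at 10.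

Step 8 (lipase desymmetrisation). The sense and level of enantiotopic-group selectivity are not known for this substrate; ee is to be checked by chiral HPLC before going on. If the acylation mode gives the S monoester or poor ee, the fallback switches to the complementary deacylation mode. It sets out from 14: both primary hydroxyls are acylated chemically (3-methylbutanoyl chloride, 2,4,6-collidine, CH2Cl2, −20 °C) to the achiral diester 2-[2-hydroxy-1,3-bis(3-methylbutanoyloxy)propan-2-yl]-4-methoxy-5-methylphenyl (E)-2-methylbut-2-enoate F4. The same lipase then removes one enantiotopic ester by alcoholysis with n-butanol in MTBE. An enzyme that acylates the pro-S arm also deacylates that arm, so the ester stays on the pro-R arm and the route is rejoined at 18.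

Step 10 (epoxide closure next to two esters). The tertiary alkoxide character that develops under base can instead attack the aryl tiglate or the isovalerate (acyl transfer), and a liberated phenoxide would then cyclise onto the mesylate. The fallback avoids an anionic oxygen altogether. It sets out from 18 (skipping the mesylate) and uses a Mitsunobu cyclodehydration (PPh3, DIAD, THF, 0 °C → rt). The primary hydroxyl is activated as its oxyphosphonium and displaced by the neutral tertiary hydroxyl with retention at the stereocentre. This goes straight to 21 and no new compound arises on the way.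

**Further compounds**
F1 | step 3 | lithium 1,3-diethoxy-2-[2-(benzyloxy)-5-methoxy-4-methylphenyl]-1,3-dioxopropan-2-olate (not isolated) | CCOC(=O)C(O[Li])(C(=O)OCC)c1cc(OC)c(C)cc1OCc1ccccc1
F2 | step 3 | diethyl 2-[2-(benzyloxy)-5-methoxy-4-methylphenyl]-2-hydroxypropanedioate | CCOC(=O)C(O)(C(=O)OCC)c1cc(OC)c(C)cc1OCc1ccccc1
F3 | step 3 | 2-[2-(benzyloxy)-5-methoxy-4-methylphenyl]propane-1,2,3-triol | OCC(O)(CO)c1cc(OC)c(C)cc1OCc1ccccc1
F4 | step 8 | 2-[2-hydroxy-1,3-bis(3-methylbutanoyloxy)propan-2-yl]-4-methoxy-5-methylphenyl (E)-2-methylbut-2-enoate | C/C=C(\C)C(=O)Oc1cc(C)c(OC)cc1C(O)(COC(=O)CC(C)C)COC(=O)CC(C)C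
F0 | step 10 | none | none
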